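## Retrosynthetic overview

1. The side-chain alkene is cut by E-selective cross-metathesis into a 2-vinyl furo[3,2-b]pyranone core and (2R,3S)-2-hydroxypent-4-en-3-yl benzoate, the latter from ethanol and acrolein gem-dibenzoate.
2. Both rings of the core form in one flask from an acyclic epoxy-triene acrylate: ring A (oxolane) by 5-endo opening of a cis-vinyl epoxide by a methoxymethyl-ether oxygen, then ring B (dihydropyranone) by acrylate ring-closing metathesis.
3. The cis-vinyl epoxide comes from reagent-controlled (Z)-chloroallylboration of an α-acryloyloxy aldehyde, then base.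
4. That aldehyde comes from (Z)-(methoxymethoxy)allylboration of prenal, acryloylation and selective ozonolysis of the prenyl alkene.
5. Ring order: ring A, then ring B, in the same operation; the side chain is attached last.

Assumption: the antipode named for each chiral ligand or borane is the one expected from the accepted facial models; should a sense of induction prove opposite, the mirror-image reagent, equally available, is used.

## Route

Step 1
Reactants: 1 acrolein; 2 benzoic anhydride
Product: 3 prop-2-ene-1,1-diyl dibenzoate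
Conditions: FeCl3 (2 mol%), CH2Cl2, 0 °C to rt
Reagents that add atoms: none
Why: Lewis-acid-catalysed acylal formation adds the anhydride across the aldehyde C=O, is atom-economic, leaves the vinyl group untouched and creates no stereocentre.

Step 2
Reactants: 3 prop-2-ene-1,1-diyl dibenzoate; 4 ethanol
Product: 5 (2R,3S)-2-hydroxypent-4-en-3-yl benzoate
Conditions: [Ir(cod)Cl]2 (2.5 mol%), (S)-SEGPHOS (5 mol%), 4-cyano-3-nitrobenzoic acid (10 mol%), Cs2CO3 (20 mol%), ethanol (3 equiv), THF, 90 °C, sealed tube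
Reagents that add atoms: none
Why: Krische-type iridium-catalysed transfer-hydrogenative carbonyl (benzoyloxy)allylation, in which ethanol is dehydrogenated to acetaldehyde and the (benzoyloxy)allyliridium formed from 3 adds through a closed chair transition state, so the (E)-σ-allyl geometry sets the anti C2/C3 relationship and the (S)-ligand sets the absolute configuration.

Step 3
Reactants: 6 3-methylbut-2-enal; 7 3-(methoxymethoxy)prop-1-ene
Product: 9 (3R,4R)-3-(methoxymethoxy)-6-methylhepta-1,5-dien-4-ol, via Z-alkoxyallylborane 8 (not isolated)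
Conditions: 7, s-BuLi, THF, −78 °C; (−)-Ipc2BOMe; BF3·OEt2; then 6, −78 °C; NaOH, H2O2
Reagents that add atoms: none
Why: Brown asymmetric (Z)-γ-alkoxyallylboration, in which the chair Zimmerman–Traxler transition state of the Z-reagent gives the syn 3,4-relationship and the isopinocampheyl groups derived from (+)-α-pinene direct attack to the Si face of the aldehyde, setting 3R,4R.

Step 4
Reactants: 9 (3R,4R)-3-(methoxymethoxy)-6-methylhepta-1,5-dien-4-ol
Product: 10 (3R,4R)-3-(methoxymethoxy)-6-methylhepta-1,5-dien-4-yl prop-2-enoate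
Conditions: acryloyl chloride, Et3N, CH2Cl2, −20 to 0 °C
Reagents that add atoms: acryloyl chloride, C=CC(=O)Cl
Why: plain O-acylation of the only free hydroxyl, which touches no stereocentre and installs the ester needed later for ring B.

Step 5
Reactants: 10 (3R,4R)-3-(methoxymethoxy)-6-methylhepta-1,5-dien-4-yl prop-2-enoate
Product: 11 (2S,3R)-3-(methoxymethoxy)-1-oxopent-4-en-2-yl prop-2-enoate
Conditions: O3, CH2Cl2, −78 °C, Sudan Red 7B end point; then Me2S, −78 °C to rt
Reagents that add atoms: ozone, [O-][O+]=O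
Why: chemoselective ozonolysis, since the electron-rich trisubstituted alkene reacts far faster than the monosubstituted vinyl group or the electron-poor acrylate, and the neutral reductive work-up leaves the α-stereocentre untouched.

Step 6
Reactants: 11 (2S,3R)-3-(methoxymethoxy)-1-oxopent-4-en-2-yl prop-2-enoate; 12 3-chloroprop-1-ene
Product: 15 (1S,2R)-2-(methoxymethoxy)-1-[(2R,3R)-3-vinyloxiran-2-yl]but-3-en-1-yl prop-2-enoate, via Z-chloroallylborane 13 (not isolated), via syn-chlorohydrin 14 (not isolated)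
Conditions: 12, (+)-Ipc2BOMe, LiN(c-C6H11)2, THF/Et2O, −95 °C; BF3·OEt2; then 11, −95 °C; aq NaOAc, H2O2; then Cs2CO3, MeCN, rt
Reagents that add atoms: none
Why: Oehlschlager–Brown (Z)-γ-chloroallylboration through a chair transition state gives the syn-chlorohydrin with Re-face attack dictated by the isopinocampheyl groups derived from (−)-α-pinene (matched to the Felkin–Anh preference of the α-acyloxy aldehyde), and intramolecular Williamson closure with inversion at the C–Cl carbon then gives the cis-epoxide, any 1,2-acyl shift to the new alkoxide being reversible and unproductive.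

Step 7
Reactants: 15 (1S,2R)-2-(methoxymethoxy)-1-[(2R,3R)-3-vinyloxiran-2-yl]but-3-en-1-yl prop-2-enoate
Product: 17 (2S,3R,3aR,7aR)-3-hydroxy-2-vinyl-2,3,3a,7a-tetrahydro-5H-furo[3,2-b]pyran-5-one, via divinyl-oxolanyl acrylate 16 (not isolated)
Conditions: (+)-camphor-10-sulfonic acid (20 mol%), MeOH (3 equiv), CH2Cl2, 0 °C to rt; then second-generation Grubbs catalyst RuCl2(=CHPh)(H2IMes)(PCy3) (5 mol%), 40 °C
Reagents that add atoms: none
Why: Proposed new method: protonation makes the allylic carbon of the cis-vinyl epoxide electrophilic, the methoxymethyl-ether oxygen attacks it 5-endo and anti to the C–O bond (SN2 inversion, hence the all-cis oxolane, ring A) and the oxonium ion sheds its methoxymethyl cation to methanol, after which the cis-disposed acrylate and neighbouring vinyl group close ring B by metathesis in the same flask while the two vinyl groups cannot close on each other without re-forming a strained oxanorbornene; the closest known reaction types are the Nicolaou acid-catalysed endo cyclisation of hydroxy vinyl epoxides, debenzylative cycloetherification by ether oxygens and acrylate ring-closing metathesis.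

Step 8
Reactants: 17 (2S,3R,3aR,7aR)-3-hydroxy-2-vinyl-2,3,3a,7a-tetrahydro-5H-furo[3,2-b]pyran-5-one; 5 (2R,3S)-2-hydroxypent-4-en-3-yl benzoate
Product: 18 (2R,3S,4E)-2-hydroxy-5-[(2S,3R,3aR,7aR)-3-hydroxy-5-oxo-2,3,3a,7a-tetrahydro-5H-furo[3,2-b]pyran-2-yl]pent-4-en-3-yl benzoate
Conditions: 5 (3 equiv), second-generation Hoveyda–Grubbs catalyst RuCl2(=CH-C6H4-2-OiPr)(H2IMes) (10 mol%), CH2Cl2, 40 °C
Reagents that add atoms: none
Why: olefin cross-metathesis of two terminal alkenes that each carry an allylic oxygen, run with excess 5, in which the conjugated lactone alkene is inert, the new disubstituted alkene forms as the E isomer under thermodynamic control and no stereocentre is touched.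

## Compound list

1 | acrolein (prop-2-enal) | C=CC=O | starting material
2 | benzoic anhydride | O=C(OC(=O)c1ccccc1)c1ccccc1 | starting material
3 | prop-2-ene-1,1-diyl dibenzoate | C=CC(OC(=O)c1ccccc1)OC(=O)c1ccccc1 | intermediate
4 | ethanol | CCO | starting material
5 | (2R,3S)-2-hydroxypent-4-en-3-yl benzoate | C[C@@H](O)[C@H](C=C)OC(=O)c1ccccc1 | intermediate
6 | 3-methylbut-2-enal (prenal) | CC(C)=CC=O | starting material
7 | 3-(methoxymethoxy)prop-1-ene (allyl methoxymethyl ether) | C=CCOCOC | starting material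
8 | [(2Z)-3-(methoxymethoxy)prop-2-en-1-yl]bis(isopinocampheyl)borane, isopinocampheyl groups as in (−)-Ipc2BOMe from (+)-α-pinene | COCO/C=C\CB([C@@H]1C[C@@H]2C[C@H]([C@H]1C)C2(C)C)[C@@H]1C[C@@H]2C[C@H]([C@H]1C)C2(C)C | intermediate
9 | (3R,4R)-3-(methoxymethoxy)-6-methylhepta-1,5-dien-4-ol | CC(C)=C[C@@H](O)[C@H](OCOC)C=C | intermediate
10 | (3R,4R)-3-(methoxymethoxy)-6-methylhepta-1,5-dien-4-yl prop-2-enoate | CC(C)=C[C@@H](OC(=O)C=C)[C@H](OCOC)C=C | intermediate
11 | (2S,3R)-3-(methoxymethoxy)-1-oxopent-4-en-2-yl prop-2-enoate | O=C[C@@H](OC(=O)C=C)[C@H](OCOC)C=C | intermediate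
12 | 3-chloroprop-1-ene (allyl chloride) | C=CCCl | starting material
13 | [(2Z)-3-chloroprop-2-en-1-yl]bis(isopinocampheyl)borane, isopinocampheyl groups as in (+)-Ipc2BOMe from (−)-α-pinene | Cl/C=C\CB([C@H]1C[C@H]2C[C@@H]([C@@H]1C)C2(C)C)[C@H]1C[C@H]2C[C@@H]([C@@H]1C)C2(C)C | intermediate
14 | (3R,4R,5S,6S)-6-chloro-5-hydroxy-3-(methoxymethoxy)octa-1,7-dien-4-yl prop-2-enoate | C=C[C@@H](OCOC)[C@H](OC(=O)C=C)[C@H](O)[C@@H](Cl)C=C | intermediate
15 | (1S,2R)-2-(methoxymethoxy)-1-[(2R,3R)-3-vinyloxiran-2-yl]but-3-en-1-yl prop-2-enoate (cis-epoxide) | C=C[C@@H](OCOC)[C@H](OC(=O)C=C)[C@@H]1O[C@@H]1C=C | intermediate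
16 | (2R,3R,4R,5S)-4-hydroxy-2,5-divinyltetrahydrofuran-3-yl prop-2-enoate (all-cis) | C=C[C@@H]1O[C@H](C=C)[C@H](OC(=O)C=C)[C@@H]1O | intermediate
17 | (2S,3R,3aR,7aR)-3-hydroxy-2-vinyl-2,3,3a,7a-tetrahydro-5H-furo[3,2-b]pyran-5-one | C=C[C@@H]1O[C@@H]2C=CC(=O)O[C@@H]2[C@@H]1O | intermediate
18 | (2R,3S,4E)-2-hydroxy-5-[(2S,3R,3aR,7aR)-3-hydroxy-5-oxo-2,3,3a,7a-tetrahydro-5H-furo[3,2-b]pyran-2-yl]pent-4-en-3-yl benzoate (CNP0140142.1) | C[C@@H](O)[C@H](/C=C/[C@@H]1O[C@@H]2C=CC(=O)O[C@@H]2[C@@H]1O)OC(=O)c1ccccc1 | target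

## Step count and risk

Total step count: 8. Longest linear sequence: 6 (steps 3 to 8, from prenal).

**Step 7, the one-flask formation of rings A and B.** The ether oxygen may be too weak a nucleophile, the acrylate carbonyl may take part in the epoxide opening, or the ruthenium catalyst may not tolerate the acid. The fallback sets out from 10 and comes back at 17, making ring B first and ring A last in separate operations. Ring-closing metathesis of 10 with the second-generation Grubbs catalyst RuCl2(=CHPh)(H2IMes)(PCy3), the prenyl alkene being a spectator, gives (5R,6R)-5-(methoxymethoxy)-6-(2-methylprop-1-en-1-yl)-5,6-dihydro-2H-pyran-2-one F1. Ozonolysis with Me2S work-up gives (2S,3R)-3-(methoxymethoxy)-6-oxo-3,6-dihydro-2H-pyran-2-carbaldehyde F2. Addition of borane 13 gives (5R,6R)-6-[(1S,2S)-2-chloro-1-hydroxybut-3-en-1-yl]-5-(methoxymethoxy)-5,6-dihydro-2H-pyran-2-one F3, which Cs2CO3 in MeCN closes to (5R,6S)-5-(methoxymethoxy)-6-[(2R,3R)-3-vinyloxiran-2-yl]-5,6-dihydro-2H-pyran-2-one F4. MgBr2·OEt2 and n-BuSH in CH2Cl2 then cleave the methoxymethyl ether, and the freed hydroxyl opens the vinyl epoxide 5-endo with inversion to give 17.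

**Step 6, chloroallylboration and epoxide closure next to an acrylate.** The α-acyloxy aldehyde may eliminate, or the acrylate may not survive the work-up and the base. The fallback sets out from 9 and comes back at 15, carrying the oxygen as a silyl ether and introducing the acrylate only after the epoxide exists. Et3SiCl and imidazole give triethyl{[(3R,4R)-3-(methoxymethoxy)-6-methylhepta-1,5-dien-4-yl]oxy}silane F5. Ozonolysis gives (2S,3R)-3-(methoxymethoxy)-2-[(triethylsilyl)oxy]pent-4-enal F6. Borane 13 gives (3S,4S,5R,6R)-3-chloro-6-(methoxymethoxy)-5-[(triethylsilyl)oxy]octa-1,7-dien-4-ol F7, which K2CO3 in MeOH closes to triethyl({(1S,2R)-2-(methoxymethoxy)-1-[(2R,3R)-3-vinyloxiran-2-yl]but-3-en-1-yl}oxy)silane F8. Bu4NF buffered with AcOH gives (1S,2R)-2-(methoxymethoxy)-1-[(2S,3R)-3-vinyloxiran-2-yl]but-3-en-1-ol F9, and acryloyl chloride with i-Pr2NEt returns 15.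

**Step 2, the iridium-catalysed coupling with ethanol.** Ethanol is a small, volatile partner, and both the enantioselectivity and benzoate migration under the basic conditions are uncertain. The fallback replaces compounds 3 and 4 by commercial methyl (R)-lactate (chiral pool with substrate control) and comes back at 5. t-BuMe2SiCl and imidazole give methyl (R)-2-[(tert-butyldimethylsilyl)oxy]propanoate F10. i-Bu2AlH at −78 °C gives (R)-2-[(tert-butyldimethylsilyl)oxy]propanal F11. Felkin–Anh addition of CH2=CHMgBr gives, after separation from the minor syn isomer, (3S,4R)-4-[(tert-butyldimethylsilyl)oxy]pent-1-en-3-ol F12. Benzoyl chloride and pyridine give (3S,4R)-4-[(tert-butyldimethylsilyl)oxy]pent-1-en-3-yl benzoate F13, and HF·pyridine removes the silyl group without acyl migration to give 5.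

## Further compounds

F1 | step 7 | (5R,6R)-5-(methoxymethoxy)-6-(2-methylprop-1-en-1-yl)-5,6-dihydro-2H-pyran-2-one | CC(C)=C[C@H]1OC(=O)C=C[C@H]1OCOC
F2 | step 7 | (2S,3R)-3-(methoxymethoxy)-6-oxo-3,6-dihydro-2H-pyran-2-carbaldehyde | O=C[C@H]1OC(=O)C=C[C@H]1OCOC
F3 | step 7 | (5R,6R)-6-[(1S,2S)-2-chloro-1-hydroxybut-3-en-1-yl]-5-(methoxymethoxy)-5,6-dihydro-2H-pyran-2-one | COCO[C@@H]1C=CC(=O)O[C@@H]1[C@H](O)[C@@H](Cl)C=C
F4 | step 7 | (5R,6S)-5-(methoxymethoxy)-6-[(2R,3R)-3-vinyloxiran-2-yl]-5,6-dihydro-2H-pyran-2-one | COCO[C@@H]1C=CC(=O)O[C@@H]1[C@@H]2O[C@@H]2C=C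
F5 | step 6 | triethyl{[(3R,4R)-3-(methoxymethoxy)-6-methylhepta-1,5-dien-4-yl]oxy}silane | CC(C)=C[C@@H](O[Si](CC)(CC)CC)[C@H](OCOC)C=C
F6 | step 6 | (2S,3R)-3-(methoxymethoxy)-2-[(triethylsilyl)oxy]pent-4-enal | O=C[C@@H](O[Si](CC)(CC)CC)[C@H](OCOC)C=C
F7 | step 6 | (3S,4S,5R,6R)-3-chloro-6-(methoxymethoxy)-5-[(triethylsilyl)oxy]octa-1,7-dien-4-ol | C=C[C@@H](OCOC)[C@H](O[Si](CC)(CC)CC)[C@H](O)[C@@H](Cl)C=C
F8 | step 6 | triethyl({(1S,2R)-2-(methoxymethoxy)-1-[(2R,3R)-3-vinyloxiran-2-yl]but-3-en-1-yl}oxy)silane | C=C[C@@H](OCOC)[C@H](O[Si](CC)(CC)CC)[C@@H]1O[C@@H]1C=C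
F9 | step 6 | (1S,2R)-2-(methoxymethoxy)-1-[(2S,3R)-3-vinyloxiran-2-yl]but-3-en-1-ol | C=C[C@@H](OCOC)[C@H](O)[C@@H]1O[C@@H]1C=C
F10 | step 2 | methyl (R)-2-[(tert-butyldimethylsilyl)oxy]propanoate | C[C@@H](O[Si](C)(C)C(C)(C)C)C(=O)OC
F11 | step 2 | (R)-2-[(tert-butyldimethylsilyl)oxy]propanal | C[C@@H](O[Si](C)(C)C(C)(C)C)C=O
F12 | step 2 | (3S,4R)-4-[(tert-butyldimethylsilyl)oxy]pent-1-en-3-ol | C[C@@H](O[Si](C)(C)C(C)(C)C)[C@H](C=C)O
F13 | step 2 | (3S,4R)-4-[(tert-butyldimethylsilyl)oxy]pent-1-en-3-yl benzoate | C[C@@H](O[Si](C)(C)C(C)(C)C)[C@H](C=C)OC(=O)c1ccccc1
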